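## The problem

Genkwanol B (33) has one carbon, C8, shared by three rings: the cyclohexadienone ring A (C4a–C5–C6–C7–C8–C8a), a dihydrofuran (O7–C2′–C3′–C8–C7) and a chroman-4-one (aryl ether O–C8–C3′–C4′ plus its benzo ring). The last two are cis-fused along C8–C3′, and ring A also carries the dihydropyran ring C (O1–C2–C3–C4) of a flavan-3-ol. Here C2′ is the furan methine bearing an aryl group, C3′ the tertiary carbinol and C4′ the aryl ketone. There are five stereocentres: C8 (S, quaternary, oxygen-bearing), C3′ (R), C2′ (S), and the trans pair C2 (R) and C3 (S).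

C8, C3′ and C2′ are contiguous. Once C8 is fixed it can direct C3′ (the angular oxygen must end cis to the C8a branch) and C2′ (aryl on the convex face, cis to the C3′ oxygen). C2 and C3 are too far from this triad for relay and need their own absolute control in a separate fragment.

The fragile points are:
- the tertiary α-ketol at C3′, which lies β to the carbonyl carbons on C8 and can cleave C8–C3′ by retro-aldol under base;
- the two 4-hydroxybenzylic C–O bonds (C2–O1 and C2′–O7), whose oxygens are vinylogous ester oxygens and can ionise in strong acid;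
- four phenols.

Ring A is a phloroglucinol held at the dienone stage only because C8 is quaternary. Read around the ring, C8a–C8–C7–C6–C5–C4a is the carbon chain of a 3,5-diketo ester. Ring A can therefore be closed by a Claisen reaction between C4a and C8a without ever passing through an aromatic ring. If the C7 carbonyl is held as the furan enol ether beforehand, C7 and C8a, which end as two different oxygen-bearing carbons, are told apart by construction.

## Retrosynthesis

**33 ⇒ 31.** The O1–C8a bond of ring C and all acetal protecting groups are cut, giving the enolised trione 31 with an open C2–C3 chain (diol as acetonide, four phenols and the C3′ hydroxyl as methoxymethyl ethers). Leaving ring C to the end lets one acid treatment do the deprotection and the ring closure. The chain is made as the erythro (2R,3S) diol because both conceivable closure modes give the 2,3-trans ring from it: addition of the C2 hydroxyl to C8a with the C2–O bond kept, or capture of a benzylic cation at C2 by the C8a enol oxygen. The forward step must close on the C8a oxygen and not on the C5 carbonyl.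

**31 ⇒ 30 (key disconnection).** The C4a–C8a bond is cut, which opens ring A to the keto ester 30: a methyl ester on quaternary C8, and an (E)-alkylidene dihydrofuran whose exocyclic carbon C6 carries the C5 ketone and the chain. Against cuts at C8–C7 or C8–C8a, this one leaves the quaternary centre untouched. Against dearomatisation routes, it needs no para-selective attack on a phloroglucinol. Compound 30 has one ring fewer and no new stereocentre is at stake. The forward reaction needs enolisation at C4a only, an intact C8–C3′ bond, and the chain on the ester side of the alkene.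

**30 ⇒ 28 ⇒ 27 ⇒ 26.** The O7–C7 bond is cut: 30 is the 5-exo oxa-Michael adduct of the C2′ alkoxide onto the ynone 28. Forming this bond from an alkyne fixes which carbon of C8 becomes the enol ether, and the protonation of the allenolate sets the alkene geometry. The ynone carbonyl is traced back through the propargylic alcohol 27 to its 4-methoxybenzyl ether 26, so that the alkyne can be carried through the earlier steps without a conjugated carbonyl.

**26 ⇒ 25 + 19.** The C3′–C2′ bond is cut by an aldol between the tetrasubstituted enol silane 25 and aldehyde 19. Oxygen must be on C3′ before carbon: the second substituent enters anti to the ester on C8, which places the carbinol branch cis to the alkyne and the C3′ oxygen cis to the ester, as the cis-fused bicycle requires. The reverse order would put the oxygen trans to the ester. The forward step must also set C2′, which an open transition state is expected to do.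

**25 ⇒ 24 ⇒ 23 ⇒ 21.** The C3′–O bond is cut: 23 is the α-hydroxylation product of the enol silane 21, protected as the methoxymethyl ether 24 while still secondary and re-enolised to 25. The configuration created at C3′ here is irrelevant because 25 is planar at that carbon.

**21 ⇒ 5 + 17.** The C8–C7 bond is cut: conjugate addition of the copper acetylide of alkyne 17 to the benzopyrylium ion of chromone ester 5. This one catalytic step creates the quaternary ether carbon with absolute control, attaches the whole side chain, and returns the product as the enol silane needed next.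

**5 ⇒ 4 ⇒ 1 + 2.** The chromone ester comes from acetophenone 1 and oxalate 2 by Claisen condensation and cyclodehydration, then protection.

**17 ⇒ 16 ⇒ 15 ⇒ 12 ⇒ 11 ⇒ 8 + 7 (+ 13); 7 ⇐ 6; 19 ⇐ 18.** The chain is cut at C5–C6 (ethynyl Grignard 13 onto the lactol of 12) and at C2–aryl (aryl Grignard from 7 onto the acid chloride of lactone acid 8). Lactone acid 8 supplies C3 with the correct configuration and C2–C5 at the correct oxidation levels, so only C2 has to be created, by reagent-controlled reduction of ketone 11. Bromide 7 and aldehyde 19 are the methoxymethyl ethers of phenols 6 and 18.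

## Roads not taken

Alternative 1: Both aryl–carbon bonds (C2–aryl and C2′–aryl) are cut, leaving the aryl-free bis(lactol acetate) A2. In the forward step a Lewis acid would ionise both anomeric acetates and the diarylzinc A3 would transfer a 4-silyloxyphenyl group to each cation, giving the protected natural product A1.
- Merits: it is the most convergent of the four plans. Both identical aryl groups come late from one reagent. The C3 acetate can steer the C2 aryl trans by neighbouring-group participation, and at C2′ the convex face is the natural one. Aryl analogues would be easy.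
- Weak points: O1 and O7 are vinylogous ester oxygens tied into the C5 carbonyl, so the two cations are poorly stabilised and ionisation must compete with Lewis-acid reactions of the dienone and of the free tertiary ketol. Two different cations must react cleanly in one flask. A2 still contains C8, C3′ and the whole spiro dienone, so the hardest part is only postponed.
- Comparison: in convergence and late variation this road is better than the chosen one, which carries both aryl groups through a 16-step linear sequence. The chosen plan sets against this an actual construction of the spiro core, with each stereocentre made by an established reaction on a simple compound (C8 in 21, C2 in 12).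

Alternative 2: The C8–C3′ bond is cut, leading back to the nine-membered diaryl ether diketone macrocycle A5, in which ring A is still a phenol and ring C is already in place. In the forward step the free C5 phenol would attack the C3′ ketone through its para carbon C8, closing the dihydrofuran and the chromanone at once and turning ring A into the dienone of A4.
- Merits: C2, C3 and ring C come intact from a preformed flavan-3-ol unit, so no late ring C closure is needed. One step makes two rings and both C8 and C3′. It would be much shorter if A5 were available.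
- Weak points: the aldol is dearomatising and its product can revert by retro-aldol with regained aromaticity, so it has to be paid for by ring strain alone. A5 is a medium ring with an enolisable, hydrate-prone 1,2-diketone and an epimerisable C2′. The relative configuration of C8 and C3′ to C2′ would rest on an unknown macrocycle conformation.
- Comparison: in step count and in the handling of C2/C3 this road is better. The chosen plan sets against it that ring A is never aromatic (the Claisen closure is downhill and is drained by deprotonation of 31) and that C8 is fixed by a catalyst, not by conformation.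

Alternative 3: The C3′–C4′ bond is cut, leading back to the aldehyde A7, a spiro furan-3-one whose C8 carries a 2-formylaryl ether. In the forward step a triazolium-derived carbene would turn the aldehyde into an acyl anion equivalent that adds to the neighbouring furanone carbonyl, closing the chromanone of A6.
- Merits: intramolecular aldehyde–ketone benzoin closure to 3-hydroxychromanones is established and mild. The new C3′ centre is tied to C8 by the cis ring fusion, which is a more reliable control than the facial bias the chosen plan uses in step 14. Ring C again comes preformed.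
- Weak points: A7 needs a quaternary aryl ether at C8 on a dienone, which means oxidative dearomatisation with a hindered phenol as nucleophile and no evident control of C8. The C2′ hydrogen of the furanone lies between O7 and the ketone and can epimerise or eliminate under the basic carbene conditions. The aldehyde is a trioxygenated, electron-rich one and the ketone is flanked by the quaternary C8.
- Comparison: for C3′ this road is the safer one, and the chosen plan has only an argued, not enforced, selectivity to set against it. In return the chosen plan makes C8 enantioselectively before anything else and avoids dearomatisation.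

Key step: step 18

Conventions and assumptions:
- Abbreviations: MOM = methoxymethyl, PMB = 4-methoxybenzyl, TBS = tert-butyldimethylsilyl, TMS = trimethylsilyl, Ar = 4-(methoxymethoxy)phenyl, Diox = (4S,5R)-5-Ar-2,2-dimethyl-1,3-dioxolan-4-yl.
- In the chromene and chromane intermediates the systematic C2 becomes C8, C3 becomes C3′ and the exocyclic carbinol carbon becomes C2′.
- Assumption: the bis(oxazoline) ligand antipode in step 10 is the one whose copper acetylide gives (2S)-21; both antipodes are available.
- Assumption: the propargylic carbinol centre made in step 6 is carried as a mixture of epimers (RS) because step 16 destroys it; likewise C3 of 22–24 is a mixture that converges in 25.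

Step 1
Reactants: 1 2′,4′,6′-trihydroxyacetophenone; 2 dimethyl oxalate
Product: 4 methyl 5,7-dihydroxy-4-oxo-4H-chromene-2-carboxylate, via diketo ester 3 (not isolated)
Conditions: NaOMe (5 equiv), MeOH, reflux; then conc. HCl, MeOH, reflux
Reagents that add atoms: none
Why: Claisen condensation of the acetyl group with the oxalate gives the 2,4-diketo ester, which cyclodehydrates under acid to the chromone-2-carboxylate; no stereocentre is involved.

Step 2
Reactants: 4 methyl 5,7-dihydroxy-4-oxo-4H-chromene-2-carboxylate
Product: 5 methyl 5,7-bis(methoxymethoxy)-4-oxo-4H-chromene-2-carboxylate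
Conditions: NaH (2.5 equiv), MOMCl (3 equiv), DMF, 0 °C to rt
Reagents that add atoms: chloromethyl methyl ether, COCCl
Why: Williamson-type O-alkylation of both phenoxides; the strong base is used because the 5-hydroxyl is hydrogen-bonded to the carbonyl.

Step 3
Reactants: 6 4-bromophenol
Product: 7 1-bromo-4-(methoxymethoxy)benzene
Conditions: MOMCl, i-Pr2NEt, CH2Cl2, 0 °C to rt
Reagents that add atoms: chloromethyl methyl ether, COCCl
Why: Standard methoxymethyl protection of a phenol.

Step 4
Reactants: 8 (2S)-5-oxooxolane-2-carboxylic acid; 7 1-bromo-4-(methoxymethoxy)benzene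
Product: 11 (5S)-5-[4-(methoxymethoxy)benzoyl]oxolan-2-one, via acid chloride 9 (not isolated), via aryl Grignard reagent 10 (not isolated)
Conditions: 8: (COCl)2, DMF (cat.), CH2Cl2, 0 °C to rt, concentrate; 7: Mg, THF, 40 °C; then combine with Fe(acac)3 (3 mol%), THF, −78 °C
Reagents that add atoms: none
Why: Iron-catalysed acylation of an aryl Grignard reagent by an acid chloride is faster at −78 °C than addition to the lactone or to the product ketone; the stereocentre comes unchanged from 8.

Step 5
Reactants: 11 (5S)-5-[4-(methoxymethoxy)benzoyl]oxolan-2-one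
Product: 12 (5S)-5-{(R)-hydroxy[4-(methoxymethoxy)phenyl]methyl}oxolan-2-one
Conditions: (R)-2-methyl-CBS-oxazaborolidine (20 mol%), BH3·SMe2, THF, −20 °C
Reagents that add atoms: none
Why: Corey–Bakshi–Shibata reduction with the aryl group as the large substituent; the (R)-catalyst should deliver hydride to the face that gives the (R)-carbinol, i.e. the erythro diol pattern, against the weaker Felkin–Anh preference of the substrate.

Step 6
Reactants: 12 (5S)-5-{(R)-hydroxy[4-(methoxymethoxy)phenyl]methyl}oxolan-2-one; 13 ethynylmagnesium bromide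
Product: 15 (1R,2S,5RS)-1-[4-(methoxymethoxy)phenyl]hept-6-yne-1,2,5-triol, via lactol 14 (not isolated)
Conditions: i-Bu2AlH (2.2 equiv), CH2Cl2, −78 °C; then HC≡CMgBr (5 equiv), THF, −78 °C to rt; aq. potassium sodium tartrate
Reagents that add atoms: none
Why: Partial reduction stops at the lactol aluminate, which on warming releases the hydroxy aldehyde for Grignard addition (one-pot reduction–alkynylation); the new carbinol centre is uncontrolled and is removed in step 16.

Step 7
Reactants: 15 (1R,2S,5RS)-1-[4-(methoxymethoxy)phenyl]hept-6-yne-1,2,5-triol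
Product: 16 (3RS)-1-Diox-pent-4-yn-3-ol
Conditions: Me2C(OMe)2, pyridinium p-toluenesulfonate (cat.), CH2Cl2, rt
Reagents that add atoms: 2,2-dimethoxypropane, COC(C)(C)OC
Why: Acetonide formation takes the 1,2-diol into a five-membered dioxolane; the propargylic hydroxyl is 1,4-related to the nearer diol oxygen and stays free.

Step 8
Reactants: 16 (3RS)-1-Diox-pent-4-yn-3-ol
Product: 17 (3RS)-3-[(4-methoxybenzyl)oxy]-5-Diox-pent-1-yne
Conditions: NaH (1.1 equiv), PMBCl, Bu4NI (cat.), THF–DMF, 0 °C to rt
Reagents that add atoms: 4-methoxybenzyl chloride, COc1ccc(CCl)cc1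
Why: Williamson etherification of the alkoxide; an ether (not an ester) is chosen so that the propargylic position carries no leaving group in the copper step.

Step 9
Reactants: 18 4-hydroxybenzaldehyde
Product: 19 4-(methoxymethoxy)benzaldehyde
Conditions: MOMCl, i-Pr2NEt, CH2Cl2, 0 °C to rt
Reagents that add atoms: chloromethyl methyl ether, COCCl
Why: Standard methoxymethyl protection of a phenol.

Step 10
Reactants: 5 methyl 5,7-bis(methoxymethoxy)-4-oxo-4H-chromene-2-carboxylate; 17 (3RS)-3-[(4-methoxybenzyl)oxy]-5-Diox-pent-1-yne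
Product: 21 methyl (2S)-4-(TBSO)-5,7-bis(MOMO)-2-[(3RS)-3-(PMBO)-5-Diox-pent-1-yn-1-yl]-2H-chromene-2-carboxylate, via benzopyrylium triflate 20 (not isolated)
Conditions: 5, TBSOTf (1.2 equiv), CH2Cl2, rt to 40 °C; then CuI (10 mol%), 2,2′-(propane-2,2-diyl)bis(4-phenyl-4,5-dihydrooxazole) (12 mol%), i-Pr2NEt, 17, toluene, −78 to −35 °C; Et3N-buffered work-up
Reagents that add atoms: tert-butyldimethylsilyl trifluoromethanesulfonate, CC(C)(C)[Si](C)(C)OS(=O)(=O)C(F)(F)F
Why: O-silylation turns the chromone into a 4-silyloxybenzopyrylium ion, and the chiral copper–bis(oxazoline) acetylide adds to its C2 (copper-catalysed enantioselective alkynylation of chromone-2-carboxylate-derived benzopyrylium ions), creating the quaternary ether centre under ligand control. The product is kept as the enol silane for the next step.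

Step 11
Reactants: 21 methyl (2S)-4-(TBSO)-5,7-bis(MOMO)-2-[(3RS)-3-(PMBO)-5-Diox-pent-1-yn-1-yl]-2H-chromene-2-carboxylate
Product: 23 methyl (2R,3RS)-3-hydroxy-5,7-bis(MOMO)-4-oxo-2-[(3RS)-3-(PMBO)-5-Diox-pent-1-yn-1-yl]chromane-2-carboxylate, via silyloxy ketone 22 (not isolated)
Conditions: mCPBA (1.1 equiv), NaHCO3, CH2Cl2, −20 to 0 °C; then HF·pyridine, pyridine–THF, 0 °C
Reagents that add atoms: 3-chloroperoxybenzoic acid, OOC(=O)c1cccc(Cl)c1
Why: Rubottom oxidation: the enol silane is by far the most electron-rich alkene, its epoxide rearranges with silyl migration to the α-silyloxy ketone, and fluoride frees the hydroxyl. The configuration formed at C3 does not matter because step 13 makes this carbon planar again.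

Step 12
Reactants: 23 methyl (2R,3RS)-3-hydroxy-5,7-bis(MOMO)-4-oxo-2-[(3RS)-3-(PMBO)-5-Diox-pent-1-yn-1-yl]chromane-2-carboxylate
Product: 24 methyl (2R,3RS)-3,5,7-tris(MOMO)-4-oxo-2-[(3RS)-3-(PMBO)-5-Diox-pent-1-yn-1-yl]chromane-2-carboxylate
Conditions: MOMCl (5 equiv), i-Pr2NEt, Bu4NI (cat.), CH2Cl2, 40 °C
Reagents that add atoms: chloromethyl methyl ether, COCCl
Why: The oxygen is protected while it is still a secondary alcohol; an acetal is chosen over a silyl ether because it cannot migrate to the neighbouring alkoxide formed in step 17.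

Step 13
Reactants: 24 methyl (2R,3RS)-3,5,7-tris(MOMO)-4-oxo-2-[(3RS)-3-(PMBO)-5-Diox-pent-1-yn-1-yl]chromane-2-carboxylate
Product: 25 methyl (2R)-3,5,7-tris(MOMO)-4-(TMSO)-2-[(3RS)-3-(PMBO)-5-Diox-pent-1-yn-1-yl]-2H-chromene-2-carboxylate
Conditions: TMSOTf (1.5 equiv), Et3N (3 equiv), CH2Cl2, −78 to 0 °C
Reagents that add atoms: trimethylsilyl trifluoromethanesulfonate, C[Si](C)(C)OS(=O)(=O)C(F)(F)F
Why: Soft enolisation: C3–H is the only α-hydrogen, and no free enolate is formed that could open the pyranone ring by β-elimination of the aryloxide and so racemise C2.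

Step 14
Reactants: 25 methyl (2R)-3,5,7-tris(MOMO)-4-(TMSO)-2-[(3RS)-3-(PMBO)-5-Diox-pent-1-yn-1-yl]-2H-chromene-2-carboxylate; 19 4-(methoxymethoxy)benzaldehyde
Product: 26 methyl (2R,3R)-3-[(S)-Ar(TMSO)methyl]-3,5,7-tris(MOMO)-4-oxo-2-[(3RS)-3-(PMBO)-5-Diox-pent-1-yn-1-yl]chromane-2-carboxylate
Conditions: (Me2N)3S(Me3SiF2) (10 mol%), THF, −78 °C
Reagents that add atoms: none
Why: Fluoride-catalysed Mukaiyama aldol with silyl transfer: C3 attacks the aldehyde on the face anti to the pseudoaxial ester on C2, so the carbinol branch ends cis to the alkyne and the OMOM group cis to the ester. In the extended open transition state the aryl group lies beside the small OMOM substituent and away from quaternary C2, which should give the (S)-carbinol (the syn-type adduct usual for cyclic enol silanes under fluoride catalysis). Silylation of the aldolate blocks retro-aldol.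

Step 15
Reactants: 26 methyl (2R,3R)-3-[(S)-Ar(TMSO)methyl]-3,5,7-tris(MOMO)-4-oxo-2-[(3RS)-3-(PMBO)-5-Diox-pent-1-yn-1-yl]chromane-2-carboxylate
Product: 27 methyl (2R,3R)-3-[(S)-Ar(TMSO)methyl]-3,5,7-tris(MOMO)-4-oxo-2-[(3RS)-3-hydroxy-5-Diox-pent-1-yn-1-yl]chromane-2-carboxylate
Conditions: DDQ (1.3 equiv), CH2Cl2–pH 7 buffer, 0 °C
Reagents that add atoms: none
Why: Oxidative cleavage of the 4-methoxybenzyl ether; the other benzylic C–H bonds are secondary, flanked by oxygenated carbons and so slower to lose hydride, and the hindered silyl ether should survive the neutral buffer.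

Step 16
Reactants: 27 methyl (2R,3R)-3-[(S)-Ar(TMSO)methyl]-3,5,7-tris(MOMO)-4-oxo-2-[(3RS)-3-hydroxy-5-Diox-pent-1-yn-1-yl]chromane-2-carboxylate
Product: 28 methyl (2R,3R)-3-[(S)-Ar(TMSO)methyl]-3,5,7-tris(MOMO)-4-oxo-2-(3-oxo-5-Diox-pent-1-yn-1-yl)chromane-2-carboxylate
Conditions: Dess–Martin periodinane, NaHCO3, CH2Cl2, 0 °C to rt
Reagents that add atoms: none
Why: Dess–Martin oxidation of a propargylic alcohol to the ynone under buffered, non-basic conditions; both carbinol epimers give the same ketone.

Step 17
Reactants: 28 methyl (2R,3R)-3-[(S)-Ar(TMSO)methyl]-3,5,7-tris(MOMO)-4-oxo-2-(3-oxo-5-Diox-pent-1-yn-1-yl)chromane-2-carboxylate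
Product: 30 (E)-alkylidene dihydrofuran keto ester (key precursor; C8 R; C3′ R; C2′ S), via hydroxy ynone 29 (not isolated)
Conditions: Bu4NF (1.1 equiv), THF, −78 to −20 °C; aq. NH4Cl
Reagents that add atoms: none
Why: Fluoride cleaves the silyl ether and the alkoxide adds to the ynone β-carbon C7 in a 5-exo-dig oxa-Michael closure that should outrun retro-aldol. The allenolate is protonated at C6 from the side of the ring oxygen, away from quaternary C8, which places the acyl group cis to C8, i.e. the (E)-alkylidene.

Step 18
Reactants: 30 (E)-alkylidene dihydrofuran keto ester (key precursor; C8 R; C3′ R; C2′ S)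
Product: 31 ring A enol with open C2–C3 chain as acetonide (C8 R; C3′ R; C2′ S)
Conditions: LiN(SiMe3)2 (2.5 equiv), THF, −78 to 0 °C; aq. NH4Cl
Reagents that add atoms: none
Why: LiN(SiMe3)2 removes a C4a proton, the only acidic C–H beside the C5 ketone (C6 is vinylic, C8 and C3′ carry no hydrogen), and the enolate adds to the ester carbonyl C8a on the neighbouring quaternary carbon; loss of methoxide gives the cyclic trione, which the second equivalent of base converts to its stabilised vinylogous carboxylate, so the Claisen equilibrium and any reversible O-acylation drain to the C-acylated ring. The closest known reaction type is the Claisen (Dieckmann-type) cyclisation of 3,5-diketo esters to cyclohexane-1,3,5-triones, the laboratory counterpart of polyketide folding; here the C7 carbonyl takes part as its furan enol ether. Ring A closes in a 6-(enolendo)-exo-trig mode, allowed by the Baldwin rules for enolates. No stereocentre is created, and C8, C3′ and C2′ have no acidic hydrogen, so none can epimerise. The step needs C-acylation from C4a alone, an intact C8–C3′ bond and a chain within reach of the ester: the first follows from the single enolisable position, the second from the methoxymethyl ether on the C3′ oxygen (no alkoxide, hence no retro-aldol), the third from the (E)-alkylidene, which holds C5 and its chain cis to C8. Because C8 is quaternary the product cannot aromatise and is obtained as the dienone tautomer of the target's ring A.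

Step 19
Reactants: 31 ring A enol with open C2–C3 chain as acetonide (C8 R; C3′ R; C2′ S)
Product: 33 genkwanol B, via deprotected open-chain enol 32 (not isolated)
Conditions: aq. HCl (3 M), THF, 45 °C, under argon
Reagents that add atoms: none
Why: Aqueous acid hydrolyses the five methoxymethyl ethers and the acetonide; ring C then closes between the C8a enol oxygen and C2, either by addition of the C2 hydroxyl to C8a and dehydration or by capture of the 4-hydroxybenzyl cation at C2 by the C8a enol oxygen trans to the C3 hydroxyl, and from the erythro diol both paths lead to the 2,3-trans ring (vinylogous ester formation from a cyclic 1,3-dione and an alcohol). Closure on the C8a oxygen gives the cross-conjugated dienone in which C5 is the carbonyl shared by both enol ethers.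

## Compound list

1 | 2′,4′,6′-trihydroxyacetophenone | CC(=O)c1c(O)cc(O)cc1O | starting material
2 | dimethyl oxalate | COC(=O)C(=O)OC | starting material
3 | methyl 2,4-dioxo-4-(2,4,6-trihydroxyphenyl)butanoate (formed in the flask) | COC(=O)C(=O)CC(=O)c1c(O)cc(O)cc1O | intermediate
4 | methyl 5,7-dihydroxy-4-oxo-4H-chromene-2-carboxylate | COC(=O)c1cc(=O)c2c(O)cc(O)cc2o1 | intermediate
5 | methyl 5,7-bis(methoxymethoxy)-4-oxo-4H-chromene-2-carboxylate | COC(=O)c1cc(=O)c2c(OCOC)cc(OCOC)cc2o1 | intermediate
6 | 4-bromophenol | Oc1ccc(Br)cc1 | starting material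
7 | 1-bromo-4-(methoxymethoxy)benzene | COCOc1ccc(Br)cc1 | intermediate
8 | (2S)-5-oxooxolane-2-carboxylic acid | OC(=O)[C@@H]1CCC(=O)O1 | starting material
9 | (2S)-5-oxooxolane-2-carbonyl chloride (formed in the flask) | ClC(=O)[C@@H]1CCC(=O)O1 | intermediate
10 | [4-(methoxymethoxy)phenyl]magnesium bromide (formed in the flask) | COCOc1ccc([Mg]Br)cc1 | intermediate
11 | (5S)-5-[4-(methoxymethoxy)benzoyl]oxolan-2-one | O=C(c1ccc(OCOC)cc1)[C@@H]1CCC(=O)O1 | intermediate
12 | (5S)-5-{(R)-hydroxy[4-(methoxymethoxy)phenyl]methyl}oxolan-2-one | O[C@H](c1ccc(OCOC)cc1)[C@@H]1CCC(=O)O1 | intermediate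
13 | ethynylmagnesium bromide | C#C[Mg]Br | starting material
14 | (5S)-5-{(R)-hydroxy[4-(methoxymethoxy)phenyl]methyl}oxolan-2-ol, anomers, present as aluminium alkoxide (formed in the flask) | O[C@H](c1ccc(OCOC)cc1)[C@@H]1CCC(O)O1 | intermediate
15 | (1R,2S,5RS)-1-[4-(methoxymethoxy)phenyl]hept-6-yne-1,2,5-triol | C#CC(O)CC[C@H](O)[C@H](O)c1ccc(OCOC)cc1 | intermediate
16 | (3RS)-1-{(4S,5R)-5-[4-(methoxymethoxy)phenyl]-2,2-dimethyl-1,3-dioxolan-4-yl}pent-4-yn-3-ol | C#CC(O)CC[C@@H]1OC(C)(C)O[C@@H]1c1ccc(OCOC)cc1 | intermediate
17 | (4S,5R)-4-{(3RS)-3-[(4-methoxybenzyl)oxy]pent-4-yn-1-yl}-5-[4-(methoxymethoxy)phenyl]-2,2-dimethyl-1,3-dioxolane | C#CC(OCc1ccc(OC)cc1)CC[C@@H]1OC(C)(C)O[C@@H]1c1ccc(OCOC)cc1 | intermediate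
18 | 4-hydroxybenzaldehyde | O=Cc1ccc(O)cc1 | starting material
19 | 4-(methoxymethoxy)benzaldehyde | COCOc1ccc(C=O)cc1 | intermediate
20 | 4-[(tert-butyldimethylsilyl)oxy]-2-(methoxycarbonyl)-5,7-bis(methoxymethoxy)chromenylium trifluoromethanesulfonate (formed in the flask) | COC(=O)c1cc(O[Si](C)(C)C(C)(C)C)c2c(OCOC)cc(OCOC)cc2[o+]1.[O-]S(=O)(=O)C(F)(F)F | intermediate
21 | methyl (2S)-4-(TBSO)-5,7-bis(MOMO)-2-[(3RS)-3-(PMBO)-5-Diox-pent-1-yn-1-yl]-2H-chromene-2-carboxylate | COC(=O)[C@]1(C#CC(OCc2ccc(OC)cc2)CC[C@@H]2OC(C)(C)O[C@@H]2c2ccc(OCOC)cc2)Oc2cc(OCOC)cc(OCOC)c2C(O[Si](C)(C)C(C)(C)C)=C1 | intermediate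
22 | methyl (2R,3RS)-3-(TBSO)-5,7-bis(MOMO)-4-oxo-2-[(3RS)-3-(PMBO)-5-Diox-pent-1-yn-1-yl]chromane-2-carboxylate (formed in the flask) | COC(=O)[C@]1(C#CC(OCc2ccc(OC)cc2)CC[C@@H]2OC(C)(C)O[C@@H]2c2ccc(OCOC)cc2)Oc2cc(OCOC)cc(OCOC)c2C(=O)C1O[Si](C)(C)C(C)(C)C | intermediate
23 | methyl (2R,3RS)-3-hydroxy-5,7-bis(MOMO)-4-oxo-2-[(3RS)-3-(PMBO)-5-Diox-pent-1-yn-1-yl]chromane-2-carboxylate | COC(=O)[C@]1(C#CC(OCc2ccc(OC)cc2)CC[C@@H]2OC(C)(C)O[C@@H]2c2ccc(OCOC)cc2)Oc2cc(OCOC)cc(OCOC)c2C(=O)C1O | intermediate
24 | methyl (2R,3RS)-3,5,7-tris(MOMO)-4-oxo-2-[(3RS)-3-(PMBO)-5-Diox-pent-1-yn-1-yl]chromane-2-carboxylate | COC(=O)[C@]1(C#CC(OCc2ccc(OC)cc2)CC[C@@H]2OC(C)(C)O[C@@H]2c2ccc(OCOC)cc2)Oc2cc(OCOC)cc(OCOC)c2C(=O)C1OCOC | intermediate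
25 | methyl (2R)-3,5,7-tris(MOMO)-4-(TMSO)-2-[(3RS)-3-(PMBO)-5-Diox-pent-1-yn-1-yl]-2H-chromene-2-carboxylate | COC(=O)[C@]1(C#CC(OCc2ccc(OC)cc2)CC[C@@H]2OC(C)(C)O[C@@H]2c2ccc(OCOC)cc2)Oc2cc(OCOC)cc(OCOC)c2C(O[Si](C)(C)C)=C1OCOC | intermediate
26 | methyl (2R,3R)-3-[(S)-Ar(TMSO)methyl]-3,5,7-tris(MOMO)-4-oxo-2-[(3RS)-3-(PMBO)-5-Diox-pent-1-yn-1-yl]chromane-2-carboxylate | COC(=O)[C@]1(C#CC(OCc2ccc(OC)cc2)CC[C@@H]2OC(C)(C)O[C@@H]2c2ccc(OCOC)cc2)Oc2cc(OCOC)cc(OCOC)c2C(=O)[C@@]1(OCOC)[C@H](c1ccc(OCOC)cc1)O[Si](C)(C)C | intermediate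
27 | methyl (2R,3R)-3-[(S)-Ar(TMSO)methyl]-3,5,7-tris(MOMO)-4-oxo-2-[(3RS)-3-hydroxy-5-Diox-pent-1-yn-1-yl]chromane-2-carboxylate | COC(=O)[C@]1(C#CC(O)CC[C@@H]2OC(C)(C)O[C@@H]2c2ccc(OCOC)cc2)Oc2cc(OCOC)cc(OCOC)c2C(=O)[C@@]1(OCOC)[C@H](c1ccc(OCOC)cc1)O[Si](C)(C)C | intermediate
28 | methyl (2R,3R)-3-[(S)-Ar(TMSO)methyl]-3,5,7-tris(MOMO)-4-oxo-2-(3-oxo-5-Diox-pent-1-yn-1-yl)chromane-2-carboxylate | COC(=O)[C@]1(C#CC(=O)CC[C@@H]2OC(C)(C)O[C@@H]2c2ccc(OCOC)cc2)Oc2cc(OCOC)cc(OCOC)c2C(=O)[C@@]1(OCOC)[C@H](c1ccc(OCOC)cc1)O[Si](C)(C)C | intermediate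
29 | methyl (2R,3R)-3-[(S)-Ar(hydroxy)methyl]-3,5,7-tris(MOMO)-4-oxo-2-(3-oxo-5-Diox-pent-1-yn-1-yl)chromane-2-carboxylate (formed in the flask) | COC(=O)[C@]1(C#CC(=O)CC[C@@H]2OC(C)(C)O[C@@H]2c2ccc(OCOC)cc2)Oc2cc(OCOC)cc(OCOC)c2C(=O)[C@@]1(OCOC)[C@@H](O)c1ccc(OCOC)cc1 | intermediate
30 | key precursor: cis-fused dihydrofuran–chromanone methyl ester on C8 (R), with C3′ (R) OMOM, C2′ (S) Ar, and an (E)-C7=C6 alkylidene carrying the C5 ketone and the CH2CH2-Diox chain | COC(=O)[C@]12Oc3cc(OCOC)cc(OCOC)c3C(=O)[C@@]1(OCOC)[C@H](c1ccc(OCOC)cc1)O/C2=C/C(=O)CC[C@@H]1OC(C)(C)O[C@@H]1c1ccc(OCOC)cc1 | intermediate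
31 | ring A enol: spiro dienone with C8a hydroxyl and C5 ketone, C4a carrying CH2-Diox; C8 (R), C3′ (R) OMOM, C2′ (S) Ar, four phenols as MOM ethers | O=C1C=C2O[C@@H](c3ccc(OCOC)cc3)[C@]3(OCOC)C(=O)c4c(OCOC)cc(OCOC)cc4O[C@]23C(O)=C1C[C@@H]1OC(C)(C)O[C@@H]1c1ccc(OCOC)cc1 | intermediate
32 | fully deprotected ring A enol with open (2R,3S)-diol chain; C8 (S), C3′ (R), C2′ (S) (formed in the flask) | O=C1C=C2O[C@@H](c3ccc(O)cc3)[C@]3(O)C(=O)c4c(O)cc(O)cc4O[C@]23C(O)=C1C[C@H](O)[C@H](O)c1ccc(O)cc1 | intermediate
33 | genkwanol B; C2 (R), C3 (S), C8 (S), C2′ (S), C3′ (R) | O=C1C=C2O[C@@H](c3ccc(O)cc3)[C@]3(O)C(=O)c4c(O)cc(O)cc4O[C@]23C2=C1C[C@H](O)[C@@H](c1ccc(O)cc1)O2 | target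

## Step count and risks

Total: 19 steps. Longest linear sequence: 16 steps (steps 3–8, then 10–19, from 6).

**Step 18 (key step).** What may go wrong: slow addition of the enolate to an ester flanked by two fully substituted carbons; loss of the (E) geometry on which the closure depends, either in step 17 (protonation from the wrong side) or by reversible addition of methoxide; or opening of the enol ether by the liberated methoxide. Fallback, independent of alkene geometry, from 28 back to 31: pyrrolidine is added to the ynone to give the enaminone F1. Mild aqueous acetic acid hydrolysis gives the free β-diketone F2 with the silyl ether kept. LiN(i-Pr)2 (3 equiv, THF, −78 to 0 °C) forms the diketone dianion, whose terminal carbanion at C4a acylates the ester to give the cyclic trione F3. HF·pyridine followed by camphorsulfonic acid with molecular sieves then removes the silyl group and condenses the C2′ hydroxyl onto the C7 carbonyl, the less hindered of the two it can reach, giving 31.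

**Step 14.** What may go wrong: poor diastereoselection at the carbinol carbon; reversal by retro-aldol before silyl transfer between two fully substituted carbons; or β-elimination of the aryloxide from the transient enolate, which would erode the configuration at C2. Fallback, which sets the carbinol centre by reduction instead of by the aldol, from 25 (with 19) back to 26: a Lewis-acid Mukaiyama aldol (BF3·OEt2, CH2Cl2, −78 °C, no free enolate) gives the carbinol epimers F4. Dess–Martin oxidation gives the non-enolisable diketone F5. Reduction with potassium tri-sec-butylborohydride at −78 °C, under Felkin–Anh control with the C3 oxygen antiperiplanar and hydride passing the carbonyl carbon C4 and not quaternary C2, gives the single alcohol F6. Silylation (TMSCl, imidazole) returns 26.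

**Step 19.** What may go wrong: ionisation at the two 4-oxybenzylic C–O bonds with epimerisation at C2 or C2′ under the acid needed for six acetal cleavages; or closure of ring C onto the C5 carbonyl instead of through the C8a oxygen. Fallback, a staged endgame from 31 to 33: pyridinium p-toluenesulfonate in MeOH–CH2Cl2 at 40 °C removes only the benzylic acetonide and closes ring C while the phenols are still masked, giving the penta-methoxymethyl ether F7. At this stage the ring closure can be equilibrated and the isomers separated. The acetals are then cleaved under non-aqueous conditions with Me3SiBr in CH2Cl2 at −30 °C, followed by aqueous NaHCO3, to give 33.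

**Step 5.** What may go wrong: mismatched double stereodifferentiation, the substrate's Felkin–Anh preference for the threo alcohol lowering the erythro selectivity of the catalyst. Fallback, which uses chelation control on an open-chain ketone, from 11 back to 16: MeNH(OMe)·HCl and Me3Al open the lactone to the α-hydroxy ketone Weinreb amide F8. Zn(BH4)2 in Et2O reduces it through the zinc chelate to the anti (erythro) diol F9. 2,2-Dimethoxypropane with acid catalysis gives the acetonide amide F10. i-Bu2AlH gives the aldehyde F11, and addition of 13 gives 16.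

## Further compounds

F1 | step 18 | enaminone: pyrrolidine adduct of ynone 28 at C7 (alkene geometry open) | COC(=O)[C@]1(C(=CC(=O)CC[C@@H]2OC(C)(C)O[C@@H]2c2ccc(OCOC)cc2)N2CCCC2)Oc2cc(OCOC)cc(OCOC)c2C(=O)[C@@]1(OCOC)[C@H](c1ccc(OCOC)cc1)O[Si](C)(C)C
F2 | step 18 | β-diketone: methyl (2S,3R)-3-[(S)-Ar(TMSO)methyl]-3,5,7-tris(MOMO)-4-oxo-2-(3,5-dioxo-5... chain: 1,3-dioxo-5-Diox-pentyl)chromane-2-carboxylate | COC(=O)[C@]1(C(=O)CC(=O)CC[C@@H]2OC(C)(C)O[C@@H]2c2ccc(OCOC)cc2)Oc2cc(OCOC)cc(OCOC)c2C(=O)[C@@]1(OCOC)[C@H](c1ccc(OCOC)cc1)O[Si](C)(C)C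
F3 | step 18 | cyclic trione (ring A closed, furan open, C2′ oxygen as TMS ether) | O=C1CC(=O)[C@]2(Oc3cc(OCOC)cc(OCOC)c3C(=O)[C@@]2(OCOC)[C@H](c3ccc(OCOC)cc3)O[Si](C)(C)C)C(O)=C1C[C@@H]1OC(C)(C)O[C@@H]1c1ccc(OCOC)cc1
F4 | step 14 | aldol adduct of 25 and 19 with free hydroxyl, carbinol epimers | COC(=O)[C@]1(C#CC(OCc2ccc(OC)cc2)CC[C@@H]2OC(C)(C)O[C@@H]2c2ccc(OCOC)cc2)Oc2cc(OCOC)cc(OCOC)c2C(=O)[C@@]1(OCOC)C(O)c1ccc(OCOC)cc1
F5 | step 14 | 3-[4-(methoxymethoxy)benzoyl] diketone from F4 | COC(=O)[C@]1(C#CC(OCc2ccc(OC)cc2)CC[C@@H]2OC(C)(C)O[C@@H]2c2ccc(OCOC)cc2)Oc2cc(OCOC)cc(OCOC)c2C(=O)[C@@]1(OCOC)C(=O)c1ccc(OCOC)cc1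
F6 | step 14 | (S)-carbinol: desilyl analogue of 26 | COC(=O)[C@]1(C#CC(OCc2ccc(OC)cc2)CC[C@@H]2OC(C)(C)O[C@@H]2c2ccc(OCOC)cc2)Oc2cc(OCOC)cc(OCOC)c2C(=O)[C@@]1(OCOC)[C@@H](O)c1ccc(OCOC)cc1
F7 | step 19 | genkwanol B penta(methoxymethyl) ether with free C3 hydroxyl (four phenols and the C3′ oxygen protected) | O=C1C=C2O[C@@H](c3ccc(OCOC)cc3)[C@]3(OCOC)C(=O)c4c(OCOC)cc(OCOC)cc4O[C@]23C2=C1C[C@H](O)[C@@H](c1ccc(OCOC)cc1)O2
F8 | step 5 | (4S)-4-hydroxy-N-methoxy-N-methyl-5-[4-(methoxymethoxy)phenyl]-5-oxopentanamide | CON(C)C(=O)CC[C@H](O)C(=O)c1ccc(OCOC)cc1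
F9 | step 5 | (4S,5R)-4,5-dihydroxy-N-methoxy-N-methyl-5-[4-(methoxymethoxy)phenyl]pentanamide | CON(C)C(=O)CC[C@H](O)[C@H](O)c1ccc(OCOC)cc1
F10 | step 5 | N-methoxy-N-methyl-3-{(4S,5R)-5-[4-(methoxymethoxy)phenyl]-2,2-dimethyl-1,3-dioxolan-4-yl}propanamide | CON(C)C(=O)CC[C@@H]1OC(C)(C)O[C@@H]1c1ccc(OCOC)cc1
F11 | step 5 | 3-{(4S,5R)-5-[4-(methoxymethoxy)phenyl]-2,2-dimethyl-1,3-dioxolan-4-yl}propanal | O=CCC[C@@H]1OC(C)(C)O[C@@H]1c1ccc(OCOC)cc1
A1 | alternative 1 | genkwanol B 3-acetate tetrakis(tert-butyldimethylsilyl) ether | O=C1C=C2O[C@@H](c3ccc(O[Si](C)(C)C(C)(C)C)cc3)[C@]3(O)C(=O)c4c(O[Si](C)(C)C(C)(C)C)cc(O[Si](C)(C)C(C)(C)C)cc4O[C@]23C2=C1C[C@H](OC(C)=O)[C@@H](c1ccc(O[Si](C)(C)C(C)(C)C)cc1)O2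
A2 | alternative 1 | aryl-free bis(lactol acetate) core (acetoxy in place of both aryl groups, anomers; C3 acetate; two phenols as TBS ethers) | O=C1C=C2OC(OC(C)=O)[C@]3(O)C(=O)c4c(O[Si](C)(C)C(C)(C)C)cc(O[Si](C)(C)C(C)(C)C)cc4O[C@]23C2=C1C[C@H](OC(C)=O)C(OC(C)=O)O2
A3 | alternative 1 | bis[4-(tert-butyldimethylsilyloxy)phenyl]zinc | CC(C)(C)[Si](C)(C)Oc1ccc([Zn]c2ccc(O[Si](C)(C)C(C)(C)C)cc2)cc1
A4 | alternative 2 | tetra-O-methoxymethyl genkwanol B (C3′ hydroxyl and one chromanone phenol free) | O=C1C=C2O[C@@H](c3ccc(OCOC)cc3)[C@]3(O)C(=O)c4c(O)cc(OCOC)cc4O[C@]23C2=C1C[C@H](OCOC)[C@@H](c1ccc(OCOC)cc1)O2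
A5 | alternative 2 | nine-membered diaryl ether 1,2-diketone macrocycle on a flavan-3-ol with free C5 phenol | Oc1cc2O[C@@H](c3ccc(OCOC)cc3)C(=O)C(=O)c3c(O)cc(OCOC)cc3Oc2c2c1C[C@H](OCOC)[C@@H](c1ccc(OCOC)cc1)O2
A6 | alternative 3 | penta-O-methoxymethyl genkwanol B (C3′ hydroxyl free) | O=C1C=C2O[C@@H](c3ccc(OCOC)cc3)[C@]3(O)C(=O)c4c(OCOC)cc(OCOC)cc4O[C@]23C2=C1C[C@H](OCOC)[C@@H](c1ccc(OCOC)cc1)O2
A7 | alternative 3 | spiro furan-3-one dienone with a 2-formyl-3,5-bis(methoxymethoxy)phenyl ether on C8 | O=C1C=C2O[C@@H](c3ccc(OCOC)cc3)C(=O)[C@@]2(Oc2cc(OCOC)cc(OCOC)c2C=O)C2=C1C[C@H](OCOC)[C@@H](c1ccc(OCOC)cc1)O2
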